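Its constants were set for the occasion; the rest is arithmetic.

At late times target must fall, since the over-reaction step consumes it, so target passes a peak. We ask how far towards that peak the delivered gas carries it.

    substrate + dissolved gas ⇌ target (K1 = 2300 M⁻¹, k1 = 0.187 M⁻¹ s⁻¹)
    gas phase ⇌ dissolved gas, rate k2*(csat - [dissolved gas]) (k2 = 0.00439 s⁻¹, csat = 5.7 mM)
    dissolved gas + target → over-reacted product (k3 = 0.0823 M⁻¹ s⁻¹)
    dissolved gas → decomposed reagent (k4 = 3.78 × 10⁻⁴ s⁻¹)
    substrate ⇌ dormant form (K5 = 0.38, k5 = 8.53 × 10⁻⁴ s⁻¹)

substrate 0.10 M; gas phase 5.7 mM (held); time 1.0 h

- at the start none of the gas is dissolved
- run time (flask): 1.0 h

- target at 1.0 h, in percent of the substrate charged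
- the change that raises the amount of target at 1.0 h, in percent of the substrate charged most ("none" if none brings more than 2 percentage points) (red / green / none)
- amount of target at 1.0 h, in percent of the substrate charged, after green

- red: doubling the saturation concentration of gas phase, all else as stated
- green: doubling the transfer coefficient of step 2, all else as stated

We reckon the rate of target formation. At the start, transfer offers

start rate = 2.50 × 10⁻⁵ M s⁻¹,

which is 90.1% of the charge over the run. Substrate and dormant form relax with a half-life of 0.0622 h, far shorter than the run, so for the run as a whole we count 72.5% of the pool as active.

The first slowing is standing [dissolved gas]. Capture by active substrate is faster than transfer, so transfer is the rate-limiting step, but the inflow still shrinks. The capture share of all first-order gas rates gives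

slowing factor = 0.740.

We replace the curve by this one mean, so gas reaching substrate is 66.6% of the charge.

The second slowing is target competing for that gas. The selectivity factor, over-reaction constant over capture constant times active share, is

κ = 0.607.

For such consecutive steps, target peaks at κ raised to κ/(1−κ):

peak = 46.2%.

We let the net rate fall in proportion to the distance left to the peak. The accumulated slowing then depends on the dose number, delivered gas per peak target:

N = 1.44, target = peak × (1 − exp(−N)) = 35.3%.

Green lowers the factor to 0.597, so

N = 2.32, target = 41.7%.

Red leaves the factor alone, so N = 2.88, larger than green's. Our curve has no fall past the peak, so we do not rank them.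

The forecast says 38.5% (36.5% to 40.5%), green best, and 43.5% (41.5% to 45.5%) after green, both above our figures: “Green therefore narrowly beats red, though the margin is within hand-calculation uncertainty.”

The simulation gives 37.5%, with green best, and 41.8% after green. Green gains 4.3 percentage points and red 2.6 points.

At N = 1.44, this flask read 11.6% over-reacted product at the asked time. The neighbour flask is charged with 0.040 M substrate, all else held. The peak formula holds no charge, so it stays at 46.2%. The factor falls to 0.532, but the smaller charge lifts the dose to N = 2.59, and the curve gives 42.7%. The neighbour flask read 41.8% target, with 21.6% substrate left and 27.0% over-reacted product.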